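The rate constants are assumed; what happens was integrated by code.

You cannot read the part reacted off the coupling's starting rate, since the nucleophile in that rate does not stay at its charge.

    nucleophile + acid set free ⇌ protonated nucleophile, settled at all times (K1 = 12 M⁻¹)
    electrophile + nucleophile → acid set free + target (k2 = 0.0030 M⁻¹ min⁻¹)
    target → over-reaction product (k3 = 0.0083 min⁻¹)
    2 nucleophile → homo dimer (k4 = 0.0011 M⁻¹ min⁻¹)
    acid set free + free base ⇌ salt of the base, settled at all times (K5 = 710 M⁻¹)

all flasks: electrophile 1.0 M; nucleophile 3.00 M; time 80 min
- spring: free base 0.300 M
- dawn: free base 0.450 M
- winter: free base 0.670 M

1. part of the electrophile that has reacted at the end, spring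
2. part of the electrophile that has reacted at the end, dawn
3. part of the electrophile that has reacted at the end, winter
4. what raising the concentration of free base from its lowest to its highest value here does to the part of the electrophile that has reacted (changes below 5 percentage points count as none) (no change / it rises / it falls)

- for a step with 2 of a species take k times the square, and two of it per event
- run time (spring): 80 min

Start with the acid set free. In spring, the equilibrium constant times the charge is 210 for the free base against 36 for the nucleophile, so I send the acid to the free base first and count the nucleophile as free.

Next comes the coupling. With the nucleophile held at its spring charge, the electrophile's half-life is 77 min, which over 80 min gives 51.3%. The loss of target, half-life 84 min, comes after the electrophile has reacted, so it does nothing to the spring answer.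

But the dimer step gives the nucleophile a first half-life τ of 152 min, and by itself it leaves the charge divided by one plus t/τ, which is 1.96 M at the end. So replace that curve by its mean: N̄ = 2.41 M, the mean nucleophile concentration over the run under the dimer step. The electrophile then decays pseudo-first-order at 0.00723 min⁻¹, and the part reacted is x = 43.9% for each recipe. The coupling spends nucleophile too, though the dimer step uses it 2.2 times as fast just after the start of winter, so x stands somewhat high.

In spring, x implies 0.439 M of acid, more than the 0.300 M of free base, so 0.139 M may end on the nucleophile. Taking half of that off N̄ lowers x by 0.94 percentage points, less than the 5 points that counts, so I commit to no change.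

The forecast gave 40.3%, 40.9% and 41.2% for spring, dawn and winter, below my x, and no change, saying “the conversions differ by only about a point”.

Spring, dawn and winter give 40.6%, 41.0% and 41.2%, a change of 0.53 points from lowest to highest free base, so no change. In winter, 55.6% of the charged nucleophile is still free at the end, which is 1.67 M, less than the 1.96 M of the dimer curve. Turned back, the winter answer corresponds to a mean of 2.21 M against N̄ of 2.41 M, which is the same 2.7 points by which x stands above the winter answer.

Read the winter flask earlier, at 50 min. The mean becomes 2.59 M, which gives 32.2%. The flask gives 30.6%.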